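**Plan**

- Retrosynthesis (labdane numbering): the C15 acid and the C19–O angelate are unmasked last; the C11–C12 bond is cut to a C11 borane and a C12–C15 bromo ester that carries C13; the C3–C4 bond of ring A is cut by a retro-[3,3] shift to a C19(=O)–O–C1 vinyl lactone; the C1–C10 (aldol) and C10–CH3 bonds lead back to (R)-carvone.
- Forward: ring B is the carvone ring; its isopropenyl group becomes the C4/C18/C19 propanoate, C10 is methylated and then added to acrolein (C1–C3) with lactonisation; ring A is closed last by Ireland–Claisen rearrangement of that lactone; C11 and the C12–C16 chain are added afterwards.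
- Enabling feature: C4 of ring A is quaternary, α to a carboxyl-level carbon (C19) and 1,4 to C1 across the ring, while C1–C3 are plain CH2; a lactone bridge C19–O–C1 fused on the C5–C10 bond of ring B therefore holds a C4 ketene acetal under a vinyl group (C2=C3) on C1, and the C1=C2 alkene left by the shift is simply reduced.
- Stereochemistry: C5 from (R)-carvone; C10 by enolate attack anti to the C5 substituent; the temporary C1 carbinol by the closed aldol transition state; C4 by suprafacial transfer from C1 in the [3,3] shift; C9 by α-face hydroboration; C13 from (R)-4-methyldihydrofuran-2(3H)-one; the angelate geometry from angelic anhydride.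

Key step: step 7

Remark: labdane numbering (C1 to C20) is used for the bicyclic core of every intermediate; (R)-4-methyldihydrofuran-2(3H)-one and angelic anhydride are taken to be purchasable.

**Step 1**
Reactants: 1 (R)-carvone
Product: 3 (5R)-5-(1-hydroxypropan-2-yl)-2-methylcyclohex-2-en-1-ol (stereoisomer mixture), via bis-boryl adduct 2 (not isolated)
Conditions: 9-BBN (2.3 equiv), THF, 0 °C to 65 °C; then NaOH, H2O2, H2O, 0 °C
Reagents that add atoms: hydrogen peroxide, OO
Why: Hydroboration–oxidation: excess 9-BBN should add to the terminal carbon of the 1,1-disubstituted isopropenyl alkene and reduce the enone carbonyl 1,2 while leaving the trisubstituted ring alkene, and the two uncontrolled new centres are erased in steps 2 and 7.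

**Step 2**
Reactants: 3 diol
Product: 4 2-[(1R)-4-methyl-5-oxocyclohex-3-en-1-yl]propanoic acid (epimer mixture at C2 of the acid)
Conditions: CrO3, H2SO4, H2O, acetone, 0 °C
Reagents that add atoms: water, O
Why: Jones oxidation should return the allylic alcohol to the enone and take the primary alcohol to the acid in one operation, so the stereoisomers of 3 converge and C5 keeps the carvone configuration.

**Step 3**
Reactants: 4 keto acid
Product: 5 methyl 2-[(1R)-4-methyl-5-oxocyclohex-3-en-1-yl]propanoate
Conditions: MeOH, H2SO4 (cat.), 65 °C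
Reagents that add atoms: methanol, CO
Why: Fischer esterification of an unhindered acid; the enone can no longer aromatise because the isopropenyl group is gone.

**Step 4**
Reactants: 5 keto ester
Product: 7 methyl 2-[(1R)-4,6-dimethyl-5-oxocyclohex-3-en-1-yl]propanoate (epimer mixture), via lithium dienolate 6 (not isolated)
Conditions: LDA (1.05 equiv), THF, −78 °C; MeI, −78 to 0 °C
Reagents that add atoms: iodomethane, CI
Why: Kinetic enolate alkylation: LDA should deprotonate the ketone α′-CH2 (more acidic and less hindered than the ester α-CH) and the cross-conjugated enolate is C-methylated; the configuration of the new centre (C10) is irrelevant because it is re-enolised in step 5.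

**Step 5**
Reactants: 7 methylated keto ester; 8 acrolein
Product: 11 vinyl lactone (trans-fused C19→C1 δ-lactone on ring B), via lithium enolate 9 (not isolated), via lithium aldolate 10 (not isolated)
Conditions: LiHMDS, THF, −78 to −40 °C; acrolein, −78 °C; warm to 0 °C; aq. NH4Cl
Reagents that add atoms: none
Why: Aldol addition–lactonisation: LiHMDS should enolise the ketone but not the ester, the tetrasubstituted enolate should add 1,2 to acrolein on the face anti to the C5 side chain (setting C10), the Zimmerman–Traxler chair (C10 methyl cis to O–Li, ring carbon trans) should place the new C1 oxygen syn to the C10 methyl, and the aldolate should close onto the methyl ester on warming, which also removes it from retro-aldol equilibrium.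

**Step 6**
Reactants: 11 vinyl lactone
Product: 12 methylidene lactone (C9=CH2 in place of the C9 ketone)
Conditions: Zn, CH2Br2, TiCl4, THF–CH2Cl2, 0 °C to rt
Reagents that add atoms: dibromomethane, BrCBr
Why: Lombardo methylenation is non-basic, selective for ketones over lactones and suited to hindered ketones; it installs C11 and removes the only other site that LDA could attack in step 7.

**Step 7**
Reactants: 12 methylidene lactone
Product: 15 12,13,14,15,16-pentanorlabda-1,7,9(11)-trien-19-oic acid, via silyl ketene acetal 13 (not isolated), via silyl ester 14 (not isolated)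
Conditions: LDA, TBSCl, THF–DMPU, −78 °C to rt; toluene, 105 °C; then 1 M HCl, THF, rt
Reagents that add atoms: none
Why: Enolisation of the lactone is trapped in situ as the cyclic silyl ketene acetal, whose O–C19(OSi)=C4 unit and the vinyl group on C1 form a 1,5-diene that should undergo a concerted, suprafacial [3,3] shift (Ireland–Claisen rearrangement of a vinyl-substituted δ-lactone, a known ring transposition of 6-alkenyl lactones to cyclohexenecarboxylic acids). Ring A closes by C3–C4 bond formation with cleavage of the C1–O bond through a boat-like six-membered transition state, the only geometry that places the cis C1=C2 alkene inside the new six-membered ring. The new quaternary centre C4 is set by the C1 carbinol centre: the vinyl group is locked axial on the α face of the trans-fused lactone, so C3 adds to the α face of C4 and the carboxyl carbon C19 is pushed to the β (axial) side, cis to the C10 methyl, with the C4 methyl equatorial; both C4 epimers of 12 converge because this centre is planar in the ketene acetal. The step needs enolisation at the lactone only, secured by the earlier conversion of the C9 ketone into a methylidene group, and O-silylation faster than ketene extrusion from the enolate, secured by the internal TBSCl quench at −78 °C. The trans ring fusion at C5 and C10 is not touched.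

**Step 8**
Reactants: 15 acid
Product: 16 12,13,14,15,16-pentanorlabda-1,7,9(11)-trien-19-ol
Conditions: LiAlH4, THF, 65 °C; aq. NaOH work-up
Reagents that add atoms: none
Why: LiAlH4 reduction of a hindered carboxylic acid to the neopentyl alcohol; the alkenes and the unactivated diene are inert.

**Step 9**
Reactants: 16 alcohol; 17 angelic anhydride
Product: 19 12,13,14,15,16-pentanorlabda-1,7,9(11)-trien-19-yl (Z)-2-methylbut-2-enoate, via lithium alkoxide 18 (not isolated)
Conditions: LiHMDS, THF, −78 °C; 17, −78 to 0 °C; aq. NH4Cl
Reagents that add atoms: none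
Why: Acylation of the pre-formed lithium alkoxide by the anhydride is fast even at a neopentyl oxygen and needs no nucleophilic acyl-transfer catalyst, so Z to E isomerisation of the angelate is not expected.

**Step 10**
Reactants: 20 (R)-4-methyldihydrofuran-2(3H)-one
Product: 21 methyl (R)-4-bromo-3-methylbutanoate
Conditions: HBr (gas), MeOH, 0 °C to rt
Reagents that add atoms: hydrogen bromide, Br; methanol, CO
Why: Bromide should open the protonated lactone by SN2 attack at the O–CH2 carbon and methanol esterifies the acid; the stereocentre is not involved.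

**Step 11**
Reactants: 19 angelate; 21 bromo ester
Product: 23 methyl (13S)-19-[(Z)-2-methylbut-2-enoyloxy]labda-1,7-dien-15-oate, via alkylborane 22 (not isolated)
Conditions: 9-BBN (1.1 equiv), THF, 0 °C to rt; then 21 (2 equiv), Pd(OAc)2 (5 mol %), PCy3 (10 mol %), K3PO4·H2O, THF, rt
Reagents that add atoms: none
Why: 9-BBN should add to the terminal carbon of the exocyclic C9=C11 alkene (the cyclohexene-type C1=C2 and the trisubstituted alkenes react far more slowly) from the α face opposite the axial C10 methyl, setting 9α-H, and the primary alkylborane is then joined to the primary bromide by alkyl–alkyl Suzuki–Miyaura coupling under ester-tolerant phosphate conditions.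

**Step 12**
Reactants: 23 dienyl diester
Product: 24 methyl (13S)-19-[(Z)-2-methylbut-2-enoyloxy]labd-7-en-15-oate
Conditions: 2-nitrobenzenesulfonylhydrazide (excess), Et3N, CH2Cl2, rt
Reagents that add atoms: none
Why: Diimide reduction: concerted syn transfer of H2 should be much faster to the cis-disubstituted C1=C2 alkene than to the trisubstituted C7=C8 and angelate alkenes, and no stereocentre is formed.

**Step 13**
Reactants: 24 methyl ester
Product: 25 (13S)-19-[(Z)-2-methylbut-2-enoyloxy]labd-7-en-15-oic acid (target)
Conditions: Me3SnOH, 1,2-dichloroethane, 70 °C; then cold 0.1 M HCl wash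
Reagents that add atoms: trimethyltin hydroxide, C[Sn](C)(C)O
Why: Me3SnOH should cleave the unhindered methyl ester and leave the neopentyl, conjugated angelate; the near-neutral conditions avoid angelate isomerisation and migration of the C7=C8 alkene.

**Compound list**

1 | (R)-carvone, (5R)-2-methyl-5-(prop-1-en-2-yl)cyclohex-2-en-1-one | CC1=CC[C@H](CC1=O)C(C)=C | starting material
2 | bis-boryl adduct of 1: 9-BBN on the side-chain CH2 and as borinate on the ring oxygen (stereoisomer mixture) | CC1=CC[C@@H](C(C)CB2C3CCCC2CCC3)CC1OB1C2CCCC1CCC2 | intermediate (not isolated)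
3 | (5R)-5-(1-hydroxypropan-2-yl)-2-methylcyclohex-2-en-1-ol (mixture at C1 and at the side-chain carbon) | CC1=CC[C@@H](C(C)CO)CC1O | intermediate
4 | 2-[(1R)-4-methyl-5-oxocyclohex-3-en-1-yl]propanoic acid (mixture at C2 of the acid) | CC1=CC[C@@H](C(C)C(=O)O)CC1=O | intermediate
5 | methyl 2-[(1R)-4-methyl-5-oxocyclohex-3-en-1-yl]propanoate (mixture at C2 of the ester) | CC1=CC[C@@H](C(C)C(=O)OC)CC1=O | intermediate
6 | lithium cross-conjugated dienolate of 5 | [Li+].[O-]C1=C[C@H](C(C)C(=O)OC)CC=C1C | intermediate (not isolated)
7 | methyl 2-[(1R)-4,6-dimethyl-5-oxocyclohex-3-en-1-yl]propanoate (mixture at ring C6 and at C2 of the ester) | CC1=CC[C@@H](C(C)C(=O)OC)C(C)C1=O | intermediate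
8 | acrolein (prop-2-enal) | C=CC=O | starting material
9 | lithium enolate of 7 (tetrasubstituted, O–Li on the ring carbonyl) | [Li+].[O-]C1=C(C)[C@H](C(C)C(=O)OC)CC=C1C | intermediate (not isolated)
10 | lithium aldolate: 1,2-adduct of 9 and acrolein, new CH(OLi)CH=CH2 group on C10 trans to the ester side chain on C5 | [Li+].[O-][C@H](C=C)[C@]1(C)C(=O)C(C)=CC[C@H]1C(C)C(=O)OC | intermediate (not isolated)
11 | 1-ethenyl-4,7,8a-trimethyl-4a,5-dihydro-1H-isochromene-3,8(4H,8aH)-dione; trans ring fusion (4a-H trans to 8a-CH3), ethenyl axial and trans to the 8a-CH3, C4 epimer mixture; labdane atoms: C19(=O)–O–C1 lactone, C9 ketone | O=C1O[C@H](C=C)[C@]2(C)C(=O)C(C)=CC[C@H]2C1C | intermediate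
12 | 1-ethenyl-4,7,8a-trimethyl-8-methylidene-1,4,4a,5,8,8a-hexahydro-3H-isochromen-3-one (configuration as 11, C9=C11H2) | O=C1O[C@H](C=C)[C@]2(C)C(=C)C(C)=CC[C@H]2C1C | intermediate
13 | cyclic tert-butyldimethylsilyl ketene acetal of 12 (C4=C19 double bond, O–Si on C19) | CC1=C(O[Si](C)(C)C(C)(C)C)O[C@H](C=C)[C@]2(C)C(=C)C(C)=CC[C@@H]12 | intermediate (not isolated)
14 | tert-butyldimethylsilyl ester of 15 | CC(C)(C)[Si](C)(C)OC(=O)[C@@]1(C)CC=C[C@]2(C)C(=C)C(C)=CC[C@@H]12 | intermediate (not isolated)
15 | 12,13,14,15,16-pentanorlabda-1,7,9(11)-trien-19-oic acid (5α-H, 10β-CH3, carboxyl β-axial on C4, 4α-CH3); 1,4a,6-trimethyl-5-methylidene-1,2,4a,5,8,8a-hexahydronaphthalene-1-carboxylic acid | OC(=O)[C@@]1(C)CC=C[C@]2(C)C(=C)C(C)=CC[C@@H]12 | intermediate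
16 | 12,13,14,15,16-pentanorlabda-1,7,9(11)-trien-19-ol | OC[C@@]1(C)CC=C[C@]2(C)C(=C)C(C)=CC[C@@H]12 | intermediate
17 | angelic anhydride, (Z)-2-methylbut-2-enoic anhydride | C/C=C(/C)C(=O)OC(=O)C(\C)=C/C | starting material
18 | lithium alkoxide of 16 | [Li+].[O-]C[C@@]1(C)CC=C[C@]2(C)C(=C)C(C)=CC[C@@H]12 | intermediate (not isolated)
19 | 12,13,14,15,16-pentanorlabda-1,7,9(11)-trien-19-yl (Z)-2-methylbut-2-enoate | C/C=C(/C)C(=O)OC[C@@]1(C)CC=C[C@]2(C)C(=C)C(C)=CC[C@@H]12 | intermediate
20 | (R)-4-methyldihydrofuran-2(3H)-one | C[C@H]1COC(=O)C1 | starting material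
21 | methyl (R)-4-bromo-3-methylbutanoate | BrC[C@H](C)CC(=O)OC | intermediate
22 | 9-[19-(angeloyloxy)-12,13,14,15,16-pentanorlabda-1,7-dien-11-yl]-9-borabicyclo[3.3.1]nonane (9α-H) | C/C=C(/C)C(=O)OC[C@@]1(C)CC=C[C@]2(C)[C@@H](CB3C4CCCC3CCC4)C(C)=CC[C@@H]12 | intermediate (not isolated)
23 | methyl (13S)-19-[(Z)-2-methylbut-2-enoyloxy]labda-1,7-dien-15-oate | C/C=C(/C)C(=O)OC[C@@]1(C)CC=C[C@]2(C)[C@@H](CC[C@H](C)CC(=O)OC)C(C)=CC[C@@H]12 | intermediate
24 | methyl (13S)-19-[(Z)-2-methylbut-2-enoyloxy]labd-7-en-15-oate | C/C=C(/C)C(=O)OC[C@@]1(C)CCC[C@]2(C)[C@@H](CC[C@H](C)CC(=O)OC)C(C)=CC[C@@H]12 | intermediate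
25 | (13S)-19-[(Z)-2-methylbut-2-enoyloxy]labd-7-en-15-oic acid (CNP0180171.1) | C/C=C(/C)C(=O)OC[C@@]1(C)CCC[C@]2(C)[C@@H](CC[C@H](C)CC(=O)O)C(C)=CC[C@@H]12 | target

**Count and risks**

Total step count: 13. Longest linear sequence: 12 (steps 1 to 9 and 11 to 13).

Steps most likely to fail:

1. Step 7. The lithium lactone enolate may fragment to a ketene and the allylic alkoxide before it is O-silylated, or the boat-type shift may be slow enough that desilylation competes. The fallback sets out from 12 and comes back at 16. DIBAL-H (toluene, −78 °C) should give the lactol F4; dehydration with MsCl and Et3N should give the cyclic enol ether F5; heating in a sealed tube at about 180 °C should bring about the aliphatic Claisen rearrangement, with the same C1 to C4 transfer but no enolate, to the aldehyde F6; NaBH4 in MeOH should then give 16.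

2. Step 5. A tetrasubstituted lithium enolate and a small aldehyde may give poor simple diastereoselection, and retro-aldol equilibration may occur while the aldolate waits to lactonise; the carbinol epimer with an equatorial vinyl group cannot reach C4. The fallback sets out from 7 and comes back at 11. The aldol is quenched at −78 °C to keep the hydroxy ester F1 as both carbinol epimers; Dess–Martin periodinane should give the vinyl diketone F2; Corey–Bakshi–Shibata reduction with the (S)-oxazaborolidine and catecholborane (quaternary carbon as the large group, hindered ring enone left alone) should give the single carbinol epimer F3 under reagent control; CSA in toluene should close it to 11.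

3. Step 11. Transmetalation of the hindered, β-branched alkylborane and oxidative addition of the β-branched bromide may both be slow, so that β-hydride elimination and protodeboronation take over. The fallback sets out from 19 and comes back at 23. 9-BBN followed by NaBO3 should give the primary alcohol F7; I2, PPh3 and imidazole should give the iodide F8; the organozinc bromide F9 is made from 21 with Zn and LiCl in THF; Negishi alkyl–alkyl coupling of F8 with F9 (Pd2(dba)3, PCyp3, N-methylimidazole, THF–NMP, 80 °C) should give 23, with the hindered partner now the electrophile.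

**Further compounds**

F1 | step 5 | methyl 2-[(1S,2R)-2-(1-hydroxyprop-2-en-1-yl)-2,4-dimethyl-3-oxocyclohex-4-en-1-yl]propanoate (both carbinol epimers, side chain on C10 trans to the propanoate on C5) | OC(C=C)[C@]1(C)C(=O)C(C)=CC[C@H]1C(C)C(=O)OC
F2 | step 5 | methyl 2-[2,4-dimethyl-3-oxo-2-(prop-2-enoyl)cyclohex-4-en-1-yl]propanoate (acryloyl on C10 trans to the propanoate on C5) | O=C(C=C)[C@]1(C)C(=O)C(C)=CC[C@H]1C(C)C(=O)OC
F3 | step 5 | single carbinol epimer of F1 (C1 oxygen syn to the C10 methyl in the zigzag drawing) | O[C@H](C=C)[C@]1(C)C(=O)C(C)=CC[C@H]1C(C)C(=O)OC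
F4 | step 7 | lactol of 12 (1-ethenyl-4,7,8a-trimethyl-8-methylidene-3,4,4a,5,8,8a-hexahydro-1H-isochromen-3-ol) | OC1O[C@H](C=C)[C@]2(C)C(=C)C(C)=CC[C@H]2C1C
F5 | step 7 | cyclic enol ether (1-ethenyl-4,7,8a-trimethyl-8-methylidene-4a,5,8,8a-tetrahydro-1H-isochromene) | CC1=CO[C@H](C=C)[C@]2(C)C(=C)C(C)=CC[C@@H]12
F6 | step 7 | 12,13,14,15,16-pentanorlabda-1,7,9(11)-trien-19-al | O=C[C@@]1(C)CC=C[C@]2(C)C(=C)C(C)=CC[C@@H]12
F7 | step 11 | 11-hydroxy-12,13,14,15,16-pentanorlabda-1,7-dien-19-yl (Z)-2-methylbut-2-enoate (9α-H) | C/C=C(/C)C(=O)OC[C@@]1(C)CC=C[C@]2(C)[C@@H](CO)C(C)=CC[C@@H]12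
F8 | step 11 | 11-iodo-12,13,14,15,16-pentanorlabda-1,7-dien-19-yl (Z)-2-methylbut-2-enoate (9α-H) | C/C=C(/C)C(=O)OC[C@@]1(C)CC=C[C@]2(C)[C@@H](CI)C(C)=CC[C@@H]12
F9 | step 11 | [(2R)-4-methoxy-2-methyl-4-oxobutyl]zinc bromide | Br[Zn]C[C@H](C)CC(=O)OC
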